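Readings and results are calculated from invented constants; scatter was added.

I decide to reckon this flask by the L left, not the L made. Friday's run and Sunday's look nearly alike: the Q and J are equal, and the difference is the L charged, twice as much on Friday.

| setting | Sunday's | Friday's | flask |
|---|---|---|---|
| L | 0.074 M | 0.15 M | 0.074 M |
| Q | 3.7 mM | 3.7 mM | 3.70 mM |
| J | 0.15 mM | 0.15 mM | 0.15 mM |
| remark | the very flask that is asked about, followed so far | run made earlier |  |
| time |  |  | 4.0 d |

- Sunday's (time / h: X / %, L / %): 3.00: 37, 55; 10.0: 59, 42; 20.0: 60, 36; 30.0: 60, 37; 40.0: 55, 35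
- Friday's (time / d: X / %, L / %): 0.625: 83, 18; 1.04: 78, 18; 1.67: 79, 16; 2.50: 80, 21; 3.00: 78, 18

(each reading ± 2 percentage points)

- the average divides the monomer in chains by the number of chains begun, living and dead together
- on the list of suspects stand: L + J -> D + X; L + D -> X + D; X + D -> L + D; Q + L -> E; 2 J -> Z
- the earlier runs do not show the number of chains; that part of a forecast is a guess

- average number of monomer units in a chain (chains begun, living or dead) at 4.0 d
- part of the L that has reacted at 4.0 d

Friday's L stays near 18.2 % of its charge, and Sunday's, from 20.0 h on, near 36.0 %, so Friday's share is about half of Sunday's. Multiplied by their charges, these readings give 27.3 mM and 26.6 mM, nearly the same [L]. I call Friday's value the floor: the [L] at which a run stops losing L, the equilibrium monomer concentration. The two runs end where they do because a like floor is set against different charges. The asked time lies beyond Sunday's last reading, so I hold the floor. Over this flask's 0.074 M it leaves 36.9 %, and I commit to 63.1 % reacted.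

The forecast, close to that, gives 63.5 % (61 % to 66 %) and a chain average of 340 (280 to 650), reading the runs as “a living polymerization at equilibrium”.

The flask gives 65.1 % reacted and a chain average of 439, above the forecast's 340.

    L + J → D + X (k = 0.00360 M⁻¹ s⁻¹)
    L + D → X + D, rate k2*[D]*[L] (k = 1.20 M⁻¹ s⁻¹)
    X + D → L + D, rate k3*[D] as long as [X] is above zero (k = 0.0310 s⁻¹)
    Q + L → E (k = 0.00650 M⁻¹ s⁻¹)
    2 J → Z (k = 0.900 M⁻¹ s⁻¹)

At 4.00 d this flask holds 1.01 × 10⁻⁴ M of D, less than the 0.15 mM of J charged. Its L, 34.9 % of the charge, is 25.8 mM, beside the floor of 27.3 mM. Set against a neighbour flask charged with 0.044 M of L, the floor leaves 62.0 % of that charge as L; that neighbour holds 58.7 %.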